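The target is a meso tetrahydrofuran: C3 and C4 hold their aroyl carbonyl carbons on one face, C2 and C5 are 4-oxygenated benzylic carbons. The two carbonyl carbons are therefore tied into a cis-fused anhydride ring, and O1–C5 and C2–C3 are disconnected. In one operation a Lewis acid opens an anhydride-fused aryl cyclopropane at its donor–acceptor bond and stitches in 4-(benzyloxy)benzaldehyde, which closes the tetrahydrofuran ring and sets C2, C3 and C5 relative to C4. The precursor is exo-6-[4-(benzyloxy)phenyl]-3-oxabicyclo[3.1.0]hexane-2,4-dione, made from the same aldehyde and maleic anhydride; the anhydride is later turned into both aryl ketones without base.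

Key step: step 3

Remark: the target has a mirror plane through O1 and the midpoint of C3–C4, so only relative configuration has to be controlled; 5, 8 and 15 are racemic and drawn as one enantiomer; the opening in step 3 is planned as an ionising, stereoconvergent process, so either C6 epimer of 6 would serve; ring atoms are numbered O1, C2–C5 as in the target.

Step 1
Reactants: 1 4-(benzyloxy)benzaldehyde
Product: 2 (E)-[4-(benzyloxy)benzylidene]hydrazine
Conditions: N2H4·H2O (10 equiv), EtOH, reflux
Reagents that add atoms: hydrazine (used as the hydrate), NN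
Why: Hydrazone formation by condensation; the large excess of hydrazine should suppress azine formation.

Step 2
Reactants: 2 (E)-[4-(benzyloxy)benzylidene]hydrazine; 3 maleic anhydride
Product: 6 exo-6-[4-(benzyloxy)phenyl]-3-oxabicyclo[3.1.0]hexane-2,4-dione, via aryldiazomethane 4 (not isolated), via 1-pyrazoline adduct 5 (not isolated)
Conditions: activated MnO2, MgSO4, CH2Cl2, 0 °C, filter; then 3, −20 → 0 °C; then hν (350 nm), 0 °C
Reagents that add atoms: none
Why: Manganese dioxide dehydrogenates the hydrazone to the aryldiazomethane, whose suprafacial 1,3-dipolar cycloaddition to the cis-alkene gives the cis-fused 1-pyrazoline with the aryl group on the side away from the anhydride, and photochemical extrusion of nitrogen then closes the cyclopropane, in which the ring fusion must stay cis and the aryl group should keep the less hindered exo position.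

Step 3
Reactants: 6 exo-6-[4-(benzyloxy)phenyl]-3-oxabicyclo[3.1.0]hexane-2,4-dione; 1 4-(benzyloxy)benzaldehyde
Product: 7 cis-fused 4,6-bis[4-(benzyloxy)phenyl]tetrahydro-1H,3H-furo[3,4-c]furan-1,3-dione with both aryl groups exo (meso)
Conditions: 1 (3 equiv), Sn(OTf)2 (20 mol %), 4 Å MS, CH2Cl2, −20 °C → rt
Reagents that add atoms: none
Why: Proposed new method: tin(II) triflate on an anhydride carbonyl should polarise the strained C1–C6 bond of 6, which joins the 4-benzyloxyphenyl donor carbon to an acyl-bearing carbon, so that it ionises to a benzylic cation paired with an anhydride enolate; the carbonyl oxygen of 1 traps the cation (O1–C5) and the enolate carbon then adds to the resulting oxocarbenium ion (C2–C3). The closest known reaction type is the Lewis-acid (3+2) annulation of 2-arylcyclopropane-1,1-diesters with aldehydes to 2,5-cis-tetrahydrofurans, from which this case differs in having one acceptor on each of two ring carbons, held in an anhydride. The tetrahydrofuran ring closes by an aldol-type attack of an enolate lying outside the new ring on an endocyclic C=O+ bond (formally 5-(enolexo)-endo-trig, the closure of the diester annulation). C3 is forced cis to C4, whose configuration is carried over from the cyclopropane, because an enolate embedded in the five-membered anhydride can only give a cis-fused bicyclo[3.3.0] system. C2 and C5 are set by the preference of both aryl groups for the convex face; since a strictly invertive opening of exo-6 would first place the C5 aryl on the concave face, the step counts on the two 4-benzyloxyphenyl groups keeping both benzylic C–O bonds ionisable under the Lewis acid, so that the mixture settles in the all-exo isomer 7. The chemoselectivity needed is capture of the cation by the aldehyde instead of loss of the C4 proton to an arylidenesuccinic anhydride, which the excess of the electron-rich aldehyde, the low temperature and the non-basic triflate counter-ion are meant to secure.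

Step 4
Reactants: 7 cis-fused 4,6-bis[4-(benzyloxy)phenyl]tetrahydro-1H,3H-furo[3,4-c]furan-1,3-dione
Product: 9 S,S'-bis(4-methylphenyl) (2R,3R,4S,5S)-2,5-bis[4-(benzyloxy)phenyl]oxolane-3,4-bis(carbothioate) (meso), via thioester acid 8 (not isolated)
Conditions: 4-MeC6H4SH (2.5 equiv), N-methylmorpholine (1.1 equiv), CH2Cl2, 0 °C; then DCC (1.2 equiv), DMAP (5 mol %), 0 °C → rt
Reagents that add atoms: 4-methylbenzenethiol, Cc1ccc(S)cc1
Why: The thiolate opens the cyclic anhydride and a Steglich-type carbodiimide thioesterification then caps the liberated acid; no bond to C3 or C4 is broken, and the weak base and low temperature are meant to prevent enolisation of the cis-bis(thioester).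

Step 5
Reactants: 10 4-bromoresorcinol
Product: 11 2,4-bis(benzyloxy)-1-bromobenzene
Conditions: BnBr (2.2 equiv), K2CO3, DMF, 60 °C
Reagents that add atoms: benzyl bromide, BrCc1ccccc1
Why: Williamson ether synthesis on both phenoxides.

Step 6
Reactants: 11 2,4-bis(benzyloxy)-1-bromobenzene
Product: 14 [2,4-bis(benzyloxy)phenyl]boronic acid, via aryllithium 12 (not isolated), via lithium aryltriisopropoxyborate 13 (not isolated)
Conditions: n-BuLi, THF, −78 °C; B(OiPr)3, −78 °C → rt; 1 M HCl
Reagents that add atoms: triisopropyl borate, CC(C)OB(OC(C)C)OC(C)C; water, O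
Why: Bromine–lithium exchange (faster at −78 °C than ortho-lithiation or attack on the benzyl ethers), borylation of the aryllithium and hydrolysis of the borate.

Step 7
Reactants: 9 S,S'-bis(4-methylphenyl) (2R,3R,4S,5S)-2,5-bis[4-(benzyloxy)phenyl]oxolane-3,4-bis(carbothioate); 14 [2,4-bis(benzyloxy)phenyl]boronic acid
Product: 16 [(2R,3R,4S,5S)-2,5-bis[4-(benzyloxy)phenyl]oxolane-3,4-diyl]bis{[2,4-bis(benzyloxy)phenyl]methanone} (meso), via keto thioester 15 (not isolated)
Conditions: 14 (4 equiv), Pd2(dba)3 (5 mol %), P(2-furyl)3 (20 mol %), CuTC (3.2 equiv), THF, 50 °C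
Reagents that add atoms: none
Why: Liebeskind–Srogl coupling: palladium(0) inserts into each acyl–sulfur bond while copper(I) thiophene-2-carboxylate binds the thiolate and activates the boronic acid, so both aryl ketones form without added base and the enolisable C3 and C4 centres and the β-alkoxy ketone motif are not exposed to epimerising or ring-opening conditions.

Step 8
Reactants: 16 [(2R,3R,4S,5S)-2,5-bis[4-(benzyloxy)phenyl]oxolane-3,4-diyl]bis{[2,4-bis(benzyloxy)phenyl]methanone}
Product: 17 [(2R,3R,4S,5S)-2,5-bis(4-hydroxyphenyl)oxolane-3,4-diyl]bis[(2,4-dihydroxyphenyl)methanone] (meso)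
Conditions: H2 (1 atm), 10% Pd/C, THF–MeOH, rt
Reagents that add atoms: none
Why: Palladium-catalysed hydrogenolysis removes the six aryl benzyl ethers, which should cleave far faster under neutral conditions at 1 atm than the ring benzylic C–O bonds or the hydrogen-bonded aryl ketones, and no stereocentre is touched.

Compound list
1 | 4-(benzyloxy)benzaldehyde | O=Cc1ccc(OCc2ccccc2)cc1 | starting material
2 | (E)-[4-(benzyloxy)benzylidene]hydrazine | N/N=C/c1ccc(OCc2ccccc2)cc1 | intermediate
3 | maleic anhydride | O=C1OC(=O)C=C1 | starting material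
4 | 1-(benzyloxy)-4-(diazomethyl)benzene | [N-]=[N+]=Cc1ccc(OCc2ccccc2)cc1 | intermediate
5 | cis-fused 3-[4-(benzyloxy)phenyl]-3,3a-dihydro-4H-furo[3,4-c]pyrazole-4,6(6aH)-dione, aryl trans to the anhydride carbon on C3a, racemic | O=C1OC(=O)[C@H]2[C@@H]1[C@H](c3ccc(OCc4ccccc4)cc3)N=N2 | intermediate
6 | exo-6-[4-(benzyloxy)phenyl]-3-oxabicyclo[3.1.0]hexane-2,4-dione (meso; aryl trans to the anhydride ring) | O=C1OC(=O)[C@H]2[C@@H]1[C@@H]2c3ccc(OCc4ccccc4)cc3 | intermediate
7 | cis-fused 4,6-bis[4-(benzyloxy)phenyl]tetrahydro-1H,3H-furo[3,4-c]furan-1,3-dione, meso, both aryl groups exo (cis to each other, trans to the anhydride carbons) | O=C1OC(=O)[C@@H]2[C@H]1[C@@H](c3ccc(OCc4ccccc4)cc3)O[C@H]2c5ccc(OCc6ccccc6)cc5 | intermediate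
8 | 2,5-bis[4-(benzyloxy)phenyl]-4-{[(4-methylphenyl)sulfanyl]carbonyl}oxolane-3-carboxylic acid, racemic; 3,4-cis, 2,5-cis, each carbonyl group trans to its neighbouring aryl | O=C(Sc1ccc(C)cc1)[C@@H]2[C@H](C(=O)O)[C@@H](c3ccc(OCc4ccccc4)cc3)O[C@H]2c5ccc(OCc6ccccc6)cc5 | intermediate
9 | S,S'-bis(4-methylphenyl) (2R,3R,4S,5S)-2,5-bis[4-(benzyloxy)phenyl]oxolane-3,4-bis(carbothioate), meso | O=C(Sc1ccc(C)cc1)[C@@H]2[C@H](C(=O)Sc3ccc(C)cc3)[C@@H](c4ccc(OCc5ccccc5)cc4)O[C@H]2c6ccc(OCc7ccccc7)cc6 | intermediate
10 | 4-bromoresorcinol (4-bromobenzene-1,3-diol) | Oc1ccc(Br)c(O)c1 | starting material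
11 | 2,4-bis(benzyloxy)-1-bromobenzene | Brc1ccc(OCc2ccccc2)cc1OCc1ccccc1 | intermediate
12 | [2,4-bis(benzyloxy)phenyl]lithium | [Li]c1ccc(OCc2ccccc2)cc1OCc1ccccc1 | intermediate
13 | lithium [2,4-bis(benzyloxy)phenyl]triisopropoxyborate | [Li+].CC(C)O[B-](OC(C)C)(OC(C)C)c1ccc(OCc2ccccc2)cc1OCc1ccccc1 | intermediate
14 | [2,4-bis(benzyloxy)phenyl]boronic acid | OB(O)c1ccc(OCc2ccccc2)cc1OCc1ccccc1 | intermediate
15 | S-(4-methylphenyl) 4-[2,4-bis(benzyloxy)benzoyl]-2,5-bis[4-(benzyloxy)phenyl]oxolane-3-carbothioate, racemic, same relative configuration as 9 | O=C(c1ccc(OCc2ccccc2)cc1OCc3ccccc3)[C@@H]4[C@H](C(=O)Sc5ccc(C)cc5)[C@@H](c6ccc(OCc7ccccc7)cc6)O[C@H]4c8ccc(OCc9ccccc9)cc8 | intermediate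
16 | [(2R,3R,4S,5S)-2,5-bis[4-(benzyloxy)phenyl]oxolane-3,4-diyl]bis{[2,4-bis(benzyloxy)phenyl]methanone}, meso | O=C(c1ccc(OCc2ccccc2)cc1OCc3ccccc3)[C@@H]4[C@H](C(=O)c5ccc(OCc6ccccc6)cc5OCc7ccccc7)[C@@H](c8ccc(OCc9ccccc9)cc8)O[C@H]4c1ccc(OCc2ccccc2)cc1 | intermediate
17 | [(2R,3R,4S,5S)-2,5-bis(4-hydroxyphenyl)oxolane-3,4-diyl]bis[(2,4-dihydroxyphenyl)methanone], meso; 3,4-cis aroyl groups, 2,5-cis aryl groups, each aroyl trans to its neighbouring aryl (CNP0237262.1) | O=C(c1ccc(O)cc1O)[C@@H]1[C@H](C(=O)c2ccc(O)cc2O)[C@@H](c2ccc(O)cc2)O[C@H]1c1ccc(O)cc1 | target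

Total step count: 8. Longest linear sequence: 6 steps (steps 1, 2, 3, 4, 7, 8); steps 5 and 6 form the boronic acid branch that joins at step 7.

Steps most likely to fail

Step 3 (the proposed annulation). The benzylic cation may lose the neighbouring proton and drain into a ring-opened alkene before the aldehyde captures it. The weakly basic anhydride may also fail to hold the Lewis acid against the excess aldehyde, or equilibration of the two benzylic centres may stop short of the all-exo isomer. The fallback is a carbonyl ylide cycloaddition, which is known chemistry; it sets out from 1 and 3 and comes back at 7. McMurry coupling of 1 (TiCl4, Zn, THF, reflux) should give (E)-4,4'-bis(benzyloxy)stilbene F1. Epoxidation with dimethyldioxirane in acetone at 0 °C should give trans-2,3-bis[4-(benzyloxy)phenyl]oxirane F2 under neutral conditions. Electron-transfer-sensitised photolysis of F2 (1,4-dicyanonaphthalene, MeCN, hν) should cleave its C–C bond to the carbonyl ylide, which adds across the cis-alkene of 3 in a 1,3-dipolar cycloaddition. Brief acid equilibration of the benzylic centres of the adduct mixture (catalytic Sn(OTf)2, CH2Cl2) should then converge on 7.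

Step 7 (double acyl coupling). Protodeboronation of the electron-rich, ortho-substituted boronic acid and slow acyl transfer at the second, crowded thioester may leave the reaction at the mono-ketone stage. The fallback forms the two ketones one at a time from organozinc partners; it sets out from 7 and 11 and comes back at 16. Bromide 11 is lithiated as in step 6 and the aryllithium 12 is transmetalated with ZnCl2 to [2,4-bis(benzyloxy)phenyl]zinc chloride F3. Rhodium(I)-catalysed acyl cross-coupling of the cyclic anhydride 7 with F3 should give the cis keto acid 4-[2,4-bis(benzyloxy)benzoyl]-2,5-bis[4-(benzyloxy)phenyl]oxolane-3-carboxylic acid F4, with the ring fusion geometry retained. Carbodiimide thioesterification with ethanethiol (EDC, DMAP cat., CH2Cl2, 0 °C) should give the S-ethyl keto thioester F5. Fukuyama coupling of F5 with F3 (PdCl2(PPh3)2, THF–toluene, rt) should deliver 16.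

Step 2 (diazoalkane cycloaddition and nitrogen loss). Tautomerisation of the 1-pyrazoline to the photostable 2-pyrazoline, or protonation of the diazoalkane by traces of maleic acid, may compete with cyclopropane formation; the diazoalkane must also be kept cold, dilute and unconcentrated. The fallback avoids free diazoalkane and photolysis by palladium-carbene transfer to a maleimide; it sets out from 1 and comes back at 6. Condensation of 1 with tosylhydrazide (MeOH, rt) gives 4-(benzyloxy)benzaldehyde tosylhydrazone F6. Palladium-catalysed cyclopropanation of N-phenylmaleimide with F6 (Pd(OAc)2 cat., LiOtBu, dioxane, 90 °C) should give exo-6-[4-(benzyloxy)phenyl]-3-phenyl-3-azabicyclo[3.1.0]hexane-2,4-dione F7, the imide ring keeping the carbonyls cis. Exhaustive alkaline hydrolysis (KOH, aqueous ethylene glycol, 120 °C; cold dilute acid) should give cis-3-[4-(benzyloxy)phenyl]cyclopropane-1,2-dicarboxylic acid F8. Acetyl chloride at rt should close F8 to 6.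

Further compounds
F1 | step 3 | (E)-4,4'-bis(benzyloxy)stilbene | c1ccccc1COc1ccc(/C=C/c2ccc(OCc3ccccc3)cc2)cc1
F2 | step 3 | trans-2,3-bis[4-(benzyloxy)phenyl]oxirane, racemic | c1ccccc1COc1ccc(cc1)[C@@H]1O[C@H]1c1ccc(OCc2ccccc2)cc1
F3 | step 7 | [2,4-bis(benzyloxy)phenyl]zinc chloride | Cl[Zn]c1ccc(OCc2ccccc2)cc1OCc1ccccc1
F4 | step 7 | 4-[2,4-bis(benzyloxy)benzoyl]-2,5-bis[4-(benzyloxy)phenyl]oxolane-3-carboxylic acid, racemic, 3,4-cis, 2,5-cis, carbonyl groups trans to neighbouring aryls | O=C(c1ccc(OCc2ccccc2)cc1OCc3ccccc3)[C@@H]4[C@H](C(=O)O)[C@@H](c5ccc(OCc6ccccc6)cc5)O[C@H]4c7ccc(OCc8ccccc8)cc7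
F5 | step 7 | S-ethyl 4-[2,4-bis(benzyloxy)benzoyl]-2,5-bis[4-(benzyloxy)phenyl]oxolane-3-carbothioate, racemic, same relative configuration | O=C(c1ccc(OCc2ccccc2)cc1OCc3ccccc3)[C@@H]4[C@H](C(=O)SCC)[C@@H](c5ccc(OCc6ccccc6)cc5)O[C@H]4c7ccc(OCc8ccccc8)cc7
F6 | step 2 | (E)-N'-[4-(benzyloxy)benzylidene]-4-methylbenzenesulfonohydrazide | Cc1ccc(cc1)S(=O)(=O)N/N=C/c1ccc(OCc2ccccc2)cc1
F7 | step 2 | exo-6-[4-(benzyloxy)phenyl]-3-phenyl-3-azabicyclo[3.1.0]hexane-2,4-dione (meso) | O=C1N(c2ccccc2)C(=O)[C@H]3[C@@H]1[C@@H]3c4ccc(OCc5ccccc5)cc4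
F8 | step 2 | cis-3-[4-(benzyloxy)phenyl]cyclopropane-1,2-dicarboxylic acid, aryl trans to both carboxyl groups (meso) | OC(=O)[C@H]1[C@@H](C(=O)O)[C@@H]1c1ccc(OCc2ccccc2)cc1
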